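**Retrosynthetic overview**
- C3–Br is put on last by electrophilic bromination of 5,7-dibromo-6-methoxyindole 12; 12 comes from indoline 11 (pyrrole-ring dehydrogenation), 11 from N-Boc indoline 10 (Boc removal), 10 from the cis-tetrahydroindole 9 (benzene-ring dehydrogenation).
- Key disconnection: C3a–C4 and C7–C7a of 9, by [4+2] cycloaddition of 3,5-dibromo-4-methoxy-2-pyranone 6 with N-Boc-2-pyrroline 7 and loss of CO2.
- Feature used: the contiguous C4(H)–C5(Br)–C6(OMe)–C7(Br) array of the benzenoid ring is the C6–C5–C4–C3 diene of the pyranone; C3a and C7a are the alkene carbons C4 and C5 of the pyrroline.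
- 6 comes from 4-methoxy-2-pyranone 4 by dibromination; 4 from methyl (E)-3-methoxybut-2-enoate 1 and ethyl formate 2.
- Ring order: sacrificial pyranone ring, then the six-membered carbocycle built onto the purchased five-membered N-ring (step 3), then benzene aromatisation, then pyrrole aromatisation.

Key step: step 3

Assumption: the target has no stereocentre, so the request for a single enantiomer is met trivially; the two ring-fusion centres of 8 and 9 are racemic and are erased in step 4.

**Step 1**
Reactants: 1 methyl (E)-3-methoxybut-2-enoate; 2 ethyl formate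
Product: 4 4-methoxy-2H-pyran-2-one, via methyl (2E)-3-methoxy-5-oxopent-2-enoate 3 (not isolated)
Conditions: LDA (2.1 equiv), THF, −78 °C; HCO2Et (3 equiv), −78 → 0 °C; AcOH quench; then TsOH (cat.), PhMe, 80 °C
Reagents that add atoms: none
Why: Kinetic γ-deprotonation of the vinylogous ester gives a lithium dienolate whose γ-carbon (cis to the ester in the E isomer) undergoes a vinylogous Claisen formylation, and the enol of 3 then closes onto the neighbouring ester by acid-catalysed enol lactonisation with loss of methanol.

**Step 2**
Reactants: 4 4-methoxy-2H-pyran-2-one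
Product: 6 3,5-dibromo-4-methoxy-2H-pyran-2-one, via 3-bromo-4-methoxy-2H-pyran-2-one 5 (not isolated)
Conditions: Br2 (2.3 equiv), NaOAc (2.5 equiv), AcOH, rt → 50 °C; aq Na2S2O3 work-up
Reagents that add atoms: bromine, BrBr
Why: Electrophilic bromination (substitution, or addition–elimination across C5=C6) should go first at C3, the β-carbon of the 4-methoxy enol ether, and then at C5, the β-carbon of the ring-oxygen enol ester; these are the only two nucleophilic ring positions and C6 is electrophilic.

**Step 3**
Reactants: 6 3,5-dibromo-4-methoxy-2H-pyran-2-one; 7 tert-butyl 2,3-dihydro-1H-pyrrole-1-carboxylate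
Product: 9 tert-butyl cis-5,7-dibromo-6-methoxy-2,3,3a,7a-tetrahydro-1H-indole-1-carboxylate (racemic), via bridged lactone cycloadduct 8 (not isolated)
Conditions: 7 (3 equiv), PhMe (1 M), BHT (cat.), NaHCO3 (s), 115 °C, sealed tube, Ar; excess 7 removed under high vacuum, crude 9 used at once
Reagents that add atoms: none
Why: The LUMO of the electron-poor pyranone diene (termini C3 and C6) and the HOMO of the enecarbamate combine in a suprafacial, probably asynchronous inverse-demand Diels–Alder reaction to give the bridged lactone 8, which on further heating loses CO2 by retro-[4+2] to leave the cyclohexa-1,3-diene 9. The closest known reaction type is the cycloaddition of 3-bromo- and 3,5-dibromo-2-pyranones with enol ethers and related donor alkenes followed by thermal decarboxylation. The six-membered carbocycle is closed by the intermolecular [4+2] cycloaddition itself, both ring bonds (C3a–C4 and C7–C7a) forming in one pericyclic event, so no separate cyclisation mode has to be satisfied. The two new ring-fusion centres C3a and C7a come out cis because both bonds form on one face of the cis ring alkene of 7; they are racemic and are erased in step 4, and the endo/exo question disappears with the lactone bridge. The selectivity that matters is regiochemistry: the nucleophilic β-carbon (C4) of 7 bonds to pyranone C6, the electrophilic terminus of the dienoate, so the nitrogen-bearing C5 joins the brominated C3 and nitrogen ends up next to C7–Br. The two bromines, and the twisting of the flanked methoxy group out of conjugation, should keep the diene electron-poor enough, while bicarbonate and BHT hold back acid- or radical-induced loss of the carbamate from 9.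

**Step 4**
Reactants: 9 tert-butyl cis-5,7-dibromo-6-methoxy-2,3,3a,7a-tetrahydro-1H-indole-1-carboxylate
Product: 10 tert-butyl 5,7-dibromo-6-methoxyindoline-1-carboxylate
Conditions: DDQ (1.1 equiv), PhMe, 0 °C → rt
Reagents that add atoms: none
Why: Quinone dehydrogenation of a cyclohexa-1,3-diene: hydride abstraction from C7a–H gives a cation stabilised by the carbamate nitrogen and the C6 methoxy group, and loss of the C3a proton forms the benzene ring, which at 0 °C to rt should be faster than ionisation of the C7a–N bond.

**Step 5**
Reactants: 10 tert-butyl 5,7-dibromo-6-methoxyindoline-1-carboxylate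
Product: 11 5,7-dibromo-6-methoxyindoline
Conditions: TFA, CH2Cl2, 0 °C → rt; aq NaHCO3 work-up
Reagents that add atoms: none
Why: Acidolytic Boc cleavage (loss of the tert-butyl cation, then decarboxylation); the only free arene position (C4) is not activated toward tert-butylation, and the aryl bromides and the methyl ether are inert to TFA.

**Step 6**
Reactants: 11 5,7-dibromo-6-methoxyindoline
Product: 12 5,7-dibromo-6-methoxy-1H-indole
Conditions: DDQ (1.05 equiv), PhMe, 0 °C → rt
Reagents that add atoms: none
Why: DDQ dehydrogenation of an N–H indoline (hydride abstraction at C2 assisted by the aniline nitrogen, then loss of the C3 proton) is a standard indoline-to-indole oxidation; the N-Boc compound would resist it, which is why the carbamate is removed first.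

**Step 7**
Reactants: 12 5,7-dibromo-6-methoxy-1H-indole
Product: 13 3,5,7-tribromo-6-methoxy-1H-indole
Conditions: NBS (1.0 equiv), DMF, 0 °C, dark
Reagents that add atoms: N-bromosuccinimide, O=C1CCC(=O)N1Br
Why: Electrophilic aromatic bromination of an indole goes at C3, the enamine β-carbon; the only free benzenoid position (C4) is meta to the methoxy group, and one equivalent of NBS at 0 °C should avoid over-bromination at C2.

**Compound list**
1 | methyl (E)-3-methoxybut-2-enoate | CO/C(C)=C/C(=O)OC | starting material
2 | ethyl formate | CCOC=O | starting material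
3 | methyl (2E)-3-methoxy-5-oxopent-2-enoate (formed as its lithium enolate, not isolated) | COC(=O)/C=C(/OC)CC=O | intermediate
4 | 4-methoxy-2H-pyran-2-one | COc1ccoc(=O)c1 | intermediate
5 | 3-bromo-4-methoxy-2H-pyran-2-one (not isolated) | COc1ccoc(=O)c1Br | intermediate
6 | 3,5-dibromo-4-methoxy-2H-pyran-2-one | COc1c(Br)coc(=O)c1Br | intermediate
7 | tert-butyl 2,3-dihydro-1H-pyrrole-1-carboxylate | CC(C)(C)OC(=O)N1CCC=C1 | starting material
8 | bridged lactone cycloadduct: tert-butyl 1,11-dibromo-10-methoxy-9-oxo-8-oxa-3-azatricyclo[5.2.2.0^2,6]undec-10-ene-3-carboxylate (racemic endo/exo mixture, pyrrolidine cis-fused, bridgehead descriptors left open, not isolated) | CC(C)(C)OC(=O)N1CC[C@H]2[C@@H]1C3(Br)C(=O)OC2C(Br)=C3OC | intermediate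
9 | tert-butyl cis-5,7-dibromo-6-methoxy-2,3,3a,7a-tetrahydro-1H-indole-1-carboxylate (racemic, one enantiomer drawn) | CC(C)(C)OC(=O)N1CC[C@H]2C=C(Br)C(OC)=C(Br)[C@@H]12 | intermediate
10 | tert-butyl 5,7-dibromo-6-methoxyindoline-1-carboxylate | CC(C)(C)OC(=O)N1CCc2cc(Br)c(OC)c(Br)c21 | intermediate
11 | 5,7-dibromo-6-methoxyindoline | COc1c(Br)cc2CCNc2c1Br | intermediate
12 | 5,7-dibromo-6-methoxy-1H-indole | COc1c(Br)cc2cc[nH]c2c1Br | intermediate
13 | 3,5,7-tribromo-6-methoxy-1H-indole | COc1c(Br)cc2c(Br)c[nH]c2c1Br | target

**Totals**
Total step count: 7. Longest linear sequence: 7 steps (1 → 4 → 6 → 9 → 10 → 11 → 12 → 13).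

**Steps most likely to fail**

Step 3 (key step). The methoxy donor may slow the cycloaddition so far that, at the temperature then needed, the enecarbamate decomposes. The diene may also aromatise before it can be oxidised, either by loss of the carbamate nitrogen or, after a 1,5-hydrogen shift, by loss of HBr. The fallback sets out from 6 and comes back at 10, replacing steps 3 and 4. Commercial N-Boc-pyrrolidin-2-one is O-silylated (TBSOTf, Et3N, CH2Cl2, 0 °C) to the silyl ketene N,O-acetal tert-butyl 5-[(tert-butyldimethylsilyl)oxy]-2,3-dihydro-1H-pyrrole-1-carboxylate F1, a much more nucleophilic 2π partner. Heating 6 with F1 in toluene should give the 7a-silyloxy bridged lactone F2 and, after CO2 loss, tert-butyl cis-5,7-dibromo-7a-[(tert-butyldimethylsilyl)oxy]-6-methoxy-2,3,3a,7a-tetrahydro-1H-indole-1-carboxylate F3. F3 carries its own leaving group and should aromatise by elimination of silanol across C3a–C7a to give 10 directly, without an oxidant. This follows the known arene synthesis from 2-pyranones and ketene acetals.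

Step 2. The second bromination at C5 may stall at the monobromide, or bromine may add across C5=C6 and open the lactone. The fallback sets out from 5 (what an incomplete bromination delivers; also available on purpose with 1 equiv NBS in MeCN) and comes back at 10. Cycloaddition of 5 with 7 under the step 3 conditions (longer heating or 10–12 kbar, since the diene is less activated) should give the monobromo bridged lactone F4 and then tert-butyl cis-7-bromo-6-methoxy-2,3,3a,7a-tetrahydro-1H-indole-1-carboxylate F5. DDQ should give tert-butyl 7-bromo-6-methoxyindoline-1-carboxylate F6. NBS in MeCN should then brominate C5, the only free position that is ortho to the methoxy group and para to the carbamate nitrogen, to give 10.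

Step 1. Formylation may occur at the α-carbon or on oxygen instead of the γ-carbon, proton transfer may quench the dienolate, or the enol ether may hydrolyse during lactonisation. The fallback sets out from 1 and comes back at 4. The lithium dienolate of 1 is trapped with monomeric formaldehyde (vinylogous aldol) to give the alkoxide of methyl (2E)-5-hydroxy-3-methoxypent-2-enoate F7, which should lactonise in the flask to 4-methoxy-5,6-dihydro-2H-pyran-2-one F8. Wohl–Ziegler bromination (NBS, AIBN, PhCF3, reflux) at the allylic C5 should give 5-bromo-4-methoxy-5,6-dihydro-2H-pyran-2-one F9, and Et3N should then eliminate HBr to give 4. This is the sequence known for making the parent 2-pyranone from its 5,6-dihydro precursor.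

**Further compounds**
F1 | step 3 | tert-butyl 5-[(tert-butyldimethylsilyl)oxy]-2,3-dihydro-1H-pyrrole-1-carboxylate | CC(C)(C)OC(=O)N1CCC=C1O[Si](C)(C)C(C)(C)C
F2 | step 3 | 7a-silyloxy bridged lactone from 6 and F1 (racemic endo/exo mixture, not isolated) | CC(C)(C)OC(=O)N1CC[C@H]2[C@]1(O[Si](C)(C)C(C)(C)C)C3(Br)C(=O)OC2C(Br)=C3OC
F3 | step 3 | tert-butyl cis-5,7-dibromo-7a-[(tert-butyldimethylsilyl)oxy]-6-methoxy-2,3,3a,7a-tetrahydro-1H-indole-1-carboxylate (racemic, not isolated) | CC(C)(C)OC(=O)N1CC[C@H]2C=C(Br)C(OC)=C(Br)[C@@]12O[Si](C)(C)C(C)(C)C
F4 | step 2 | monobromo bridged lactone from 5 and 7 (racemic endo/exo mixture, not isolated) | CC(C)(C)OC(=O)N1CC[C@H]2[C@@H]1C3(Br)C(=O)OC2C=C3OC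
F5 | step 2 | tert-butyl cis-7-bromo-6-methoxy-2,3,3a,7a-tetrahydro-1H-indole-1-carboxylate (racemic) | CC(C)(C)OC(=O)N1CC[C@H]2C=CC(OC)=C(Br)[C@@H]12
F6 | step 2 | tert-butyl 7-bromo-6-methoxyindoline-1-carboxylate | CC(C)(C)OC(=O)N1CCc2ccc(OC)c(Br)c21
F7 | step 1 | methyl (2E)-5-hydroxy-3-methoxypent-2-enoate (as lithium alkoxide, not isolated) | COC(=O)/C=C(/OC)CCO
F8 | step 1 | 4-methoxy-5,6-dihydro-2H-pyran-2-one | COC1=CC(=O)OCC1
F9 | step 1 | 5-bromo-4-methoxy-5,6-dihydro-2H-pyran-2-one (racemic) | COC1=CC(=O)OCC1Br
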